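**Retrosynthetic overview**
1. Target 22 ⇐ stearoylation of the one free primary OH of the diallyl ether of (+)-lariciresinol (19), then Pd(PPh3)4-catalysed removal of both phenol allyl ethers.
2. Tetrahydrofuran ring of 19 ⇐ triol 17 by stereoconvergent SN1 etherification (benzylic C-2 to O-1), giving the 2,3-trans ring.
3. Triol 17 ⇐ reduction of aldol adduct 16; key C–C bond (future C-2–C-3) ⇐ intermolecular aldol of the lithium enolate of (R)-lactone 12 with O-allylvanillin 14, anti to the benzyl group.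
4. Lactone 12 ⇐ Evans alkylation of acyl oxazolidinone 7 with tert-butyl bromoacetate (sets future C-4); 7 ⇐ ferulic acid.
5. Ring order: butyrolactone first (step 7), opened by reduction (step 10), tetrahydrofuran last (step 11).

Assumption: the target is read as the (2S,3R,4R) primary stearate of (+)-lariciresinol, and ferulic acid, vanillin, (S)-4-benzyl-1,3-oxazolidin-2-one, tert-butyl bromoacetate and stearoyl chloride are bought.

**Step 1**
Reactants: 1 ferulic acid
Product: 2 3-(4-hydroxy-3-methoxyphenyl)propanoic acid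
Conditions: H2 (1 atm), Pd/C (10 wt% Pd), MeOH, rt
Reagents that add atoms: none
Why: Heterogeneous catalytic hydrogenation saturates only the cinnamic C=C and leaves arene, phenol and acid alone.

**Step 2**
Reactants: 2 3-(4-hydroxy-3-methoxyphenyl)propanoic acid
Product: 3 prop-2-enyl 3-[3-methoxy-4-(prop-2-enyloxy)phenyl]propanoate
Conditions: allyl bromide (2.5 equiv), K2CO3 (3 equiv), DMF, 50 °C
Reagents that add atoms: allyl bromide, C=CCBr
Why: Williamson etherification of the phenoxide and SN2 O-alkylation of the carboxylate install an allyl ether that tolerates the later enolate, hydride and acid steps and comes off without hydrogenolysis.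

**Step 3**
Reactants: 3 prop-2-enyl 3-[3-methoxy-4-(prop-2-enyloxy)phenyl]propanoate
Product: 4 3-[3-methoxy-4-(prop-2-enyloxy)phenyl]propanoic acid
Conditions: LiOH·H2O (3 equiv), THF/MeOH/H2O, rt; then 1 M HCl to pH 2
Reagents that add atoms: lithium hydroxide, [Li+].[OH-]
Why: Saponification cleaves only the allyl ester because an aryl allyl ether is inert to hydroxide.

**Step 4**
Reactants: 4 3-[3-methoxy-4-(prop-2-enyloxy)phenyl]propanoic acid; 5 (S)-4-benzyl-1,3-oxazolidin-2-one
Product: 7 (4S)-4-benzyl-3-{3-[3-methoxy-4-(prop-2-enyloxy)phenyl]propanoyl}-1,3-oxazolidin-2-one, via mixed pivalic anhydride 6 (not isolated)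
Conditions: pivaloyl chloride (1.05 equiv), Et3N (2.5 equiv), THF, −20 → 0 °C; then 5 (1.0 equiv), LiCl (1.1 equiv), rt
Reagents that add atoms: pivaloyl chloride, CC(C)(C)C(=O)Cl (its atoms stay only in intermediate 6)
Why: Mixed-anhydride N-acylation, in which the hindered pivaloyl carbonyl steers the LiCl-activated oxazolidinone onto the wanted acyl group; no stereocentre is formed.

**Step 5**
Reactants: 7 (4S)-4-benzyl-3-{3-[3-methoxy-4-(prop-2-enyloxy)phenyl]propanoyl}-1,3-oxazolidin-2-one; 8 tert-butyl bromoacetate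
Product: 10 tert-butyl (3R)-3-{[(4S)-4-benzyl-2-oxo-1,3-oxazolidin-3-yl]carbonyl}-4-[3-methoxy-4-(prop-2-enyloxy)phenyl]butanoate, via sodium Z-enolate 9 (not isolated)
Conditions: NaN(SiMe3)2 (1.1 equiv), THF, −78 °C, 1 h; then 8 (2 equiv), −78 → −40 °C; aq NH4Cl
Reagents that add atoms: sodium bis(trimethylsilyl)amide, C[Si](C)(C)[N-][Si](C)(C)C.[Na+] (only its sodium, held in intermediate 9)
Why: Evans asymmetric alkylation, in which the chelated Z-enolate is alkylated on the face opposite the benzyl group of the (S)-auxiliary, setting the future ring C-4 as R (dr typically ≥ 95:5, minor isomer removed by chromatography).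

**Step 6**
Reactants: 10 tert-butyl (3R)-3-{[(4S)-4-benzyl-2-oxo-1,3-oxazolidin-3-yl]carbonyl}-4-[3-methoxy-4-(prop-2-enyloxy)phenyl]butanoate
Product: 11 tert-butyl (3R)-3-(hydroxymethyl)-4-[3-methoxy-4-(prop-2-enyloxy)phenyl]butanoate
Conditions: LiBH4 (1.5 equiv), MeOH (1.5 equiv), THF, 0 °C
Reagents that add atoms: none
Why: Chemoselective reductive cleavage of the imide carbonyl by borohydride spares the hindered tert-butyl ester, does not epimerise the stereocentre, and returns the auxiliary.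

**Step 7**
Reactants: 11 tert-butyl (3R)-3-(hydroxymethyl)-4-[3-methoxy-4-(prop-2-enyloxy)phenyl]butanoate
Product: 12 (4R)-4-[3-methoxy-4-(prop-2-enyloxy)benzyl]dihydrofuran-2(3H)-one
Conditions: p-TsOH·H2O (0.1 equiv), toluene, 80 °C
Reagents that add atoms: none
Why: Acid-catalysed lactonisation (intramolecular transesterification to a five-membered ring) expels tert-butanol without touching the stereocentre.

**Step 8**
Reactants: 13 vanillin
Product: 14 3-methoxy-4-(prop-2-enyloxy)benzaldehyde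
Conditions: allyl bromide (1.2 equiv), K2CO3 (1.5 equiv), DMF, rt
Reagents that add atoms: allyl bromide, C=CCBr
Why: Williamson ether synthesis on the acidic phenol gives the aldehyde partner with the same protecting group as the lactone.

**Step 9**
Reactants: 12 (4R)-4-[3-methoxy-4-(prop-2-enyloxy)benzyl]dihydrofuran-2(3H)-one; 14 3-methoxy-4-(prop-2-enyloxy)benzaldehyde
Product: 16 (3S,4R)-3-{hydroxy[3-methoxy-4-(prop-2-enyloxy)phenyl]methyl}-4-[3-methoxy-4-(prop-2-enyloxy)benzyl]dihydrofuran-2(3H)-one as both carbinol epimers, via lithium enolate 15 (not isolated)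
Conditions: LiN(iPr)2 (1.1 equiv), THF, −78 °C, 45 min; then 14 (1.2 equiv), −78 °C, 1 h; sat. aq NH4Cl at −78 °C
Reagents that add atoms: lithium diisopropylamide, CC(C)[N-]C(C)C.[Li+] (only its lithium, held in intermediate 15)
Why: Intermolecular aldol addition joins the two halves at the future C-2–C-3 bond, the aldehyde approaching the enolate face anti to the C-4 arylmethyl group so that C-3 is set trans; the carbinol epimer mixture is harmless because step 11 passes through a planar benzylic cation, and the cold quench prevents retro-aldol.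

**Step 10**
Reactants: 16 (3S,4R)-3-{hydroxy[3-methoxy-4-(prop-2-enyloxy)phenyl]methyl}-4-[3-methoxy-4-(prop-2-enyloxy)benzyl]dihydrofuran-2(3H)-one
Product: 17 (2R,3R)-2-{hydroxy[3-methoxy-4-(prop-2-enyloxy)phenyl]methyl}-3-[3-methoxy-4-(prop-2-enyloxy)benzyl]butane-1,4-diol as both carbinol epimers
Conditions: LiAlH4 (3 equiv), THF, 0 °C → rt; H2O then aq NaOH work-up
Reagents that add atoms: none
Why: Hydride reduction of the lactone to the 1,4-diol touches neither stereocentre nor the aryl allyl ethers.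

**Step 11**
Reactants: 17 (2R,3R)-2-{hydroxy[3-methoxy-4-(prop-2-enyloxy)phenyl]methyl}-3-[3-methoxy-4-(prop-2-enyloxy)benzyl]butane-1,4-diol
Product: 19 {(2S,3R,4R)-2-[3-methoxy-4-(prop-2-enyloxy)phenyl]-4-[3-methoxy-4-(prop-2-enyloxy)benzyl]tetrahydrofuran-3-yl}methanol, via benzylic cation 18 (not isolated)
Conditions: camphor-10-sulfonic acid (0.1 equiv), CH2Cl2, 0 °C → rt; Et3N as soon as 17 is consumed
Reagents that add atoms: none
Why: SN1 cycloetherification, in which both carbinol epimers ionise to the same p-alkoxybenzylic cation and the hydroxymethyl on the benzyl-bearing carbon closes the five-membered ring (the other one could only give an oxetane), placing the aryl group trans to the neighbouring CH2OH (favoured kinetically and thermodynamically) and so setting C-2 as S.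

**Step 12**
Reactants: 19 {(2S,3R,4R)-2-[3-methoxy-4-(prop-2-enyloxy)phenyl]-4-[3-methoxy-4-(prop-2-enyloxy)benzyl]tetrahydrofuran-3-yl}methanol; 20 stearoyl chloride
Product: 21 {(2S,3R,4R)-2-[3-methoxy-4-(prop-2-enyloxy)phenyl]-4-[3-methoxy-4-(prop-2-enyloxy)benzyl]tetrahydrofuran-3-yl}methyl octadecanoate
Conditions: 20 (1.2 equiv), Et3N (2 equiv), DMAP (0.1 equiv), CH2Cl2, 0 °C → rt
Reagents that add atoms: none
Why: DMAP-catalysed acylation (nucleophilic catalysis) of the only free hydroxyl in the molecule.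

**Step 13**
Reactants: 21 {(2S,3R,4R)-2-[3-methoxy-4-(prop-2-enyloxy)phenyl]-4-[3-methoxy-4-(prop-2-enyloxy)benzyl]tetrahydrofuran-3-yl}methyl octadecanoate
Product: 22 [(2S,3R,4R)-2-(4-hydroxy-3-methoxyphenyl)-4-(4-hydroxy-3-methoxybenzyl)tetrahydrofuran-3-yl]methyl octadecanoate
Conditions: Pd(PPh3)4 (5 mol%), morpholine (10 equiv), degassed THF, rt
Reagents that add atoms: none
Why: Tsuji–Trost deallylation, in which zerovalent palladium ionises each aryl allyl ether to a π-allyl complex that morpholine captures, freeing both phenols without touching the ester, the benzylic ring ether or any stereocentre.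

**Compound list**
1 | ferulic acid, (E)-3-(4-hydroxy-3-methoxyphenyl)prop-2-enoic acid | COc1cc(/C=C/C(=O)O)ccc1O | starting material
2 | 3-(4-hydroxy-3-methoxyphenyl)propanoic acid | COc1cc(CCC(=O)O)ccc1O | intermediate
3 | prop-2-enyl 3-[3-methoxy-4-(prop-2-enyloxy)phenyl]propanoate | C=CCOC(=O)CCc1ccc(OCC=C)c(OC)c1 | intermediate
4 | 3-[3-methoxy-4-(prop-2-enyloxy)phenyl]propanoic acid | OC(=O)CCc1ccc(OCC=C)c(OC)c1 | intermediate
5 | (S)-4-benzyl-1,3-oxazolidin-2-one | O=C1N[C@@H](Cc2ccccc2)CO1 | starting material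
6 | mixed anhydride of 4 with pivalic acid | CC(C)(C)C(=O)OC(=O)CCc1ccc(OCC=C)c(OC)c1 | intermediate (not isolated)
7 | (4S)-4-benzyl-3-{3-[3-methoxy-4-(prop-2-enyloxy)phenyl]propanoyl}-1,3-oxazolidin-2-one | O=C(CCc1ccc(OCC=C)c(OC)c1)N1[C@@H](Cc2ccccc2)COC1=O | intermediate
8 | tert-butyl bromoacetate | CC(C)(C)OC(=O)CBr | starting material
9 | sodium (Z)-enolate of 7 | [Na+].[O-]/C(=C\Cc1ccc(OCC=C)c(OC)c1)N1[C@@H](Cc2ccccc2)COC1=O | intermediate (not isolated)
10 | tert-butyl (3R)-3-{[(4S)-4-benzyl-2-oxo-1,3-oxazolidin-3-yl]carbonyl}-4-[3-methoxy-4-(prop-2-enyloxy)phenyl]butanoate | CC(C)(C)OC(=O)C[C@@H](Cc1ccc(OCC=C)c(OC)c1)C(=O)N1[C@@H](Cc2ccccc2)COC1=O | intermediate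
11 | tert-butyl (3R)-3-(hydroxymethyl)-4-[3-methoxy-4-(prop-2-enyloxy)phenyl]butanoate | CC(C)(C)OC(=O)C[C@@H](Cc1ccc(OCC=C)c(OC)c1)CO | intermediate
12 | (4R)-4-[3-methoxy-4-(prop-2-enyloxy)benzyl]dihydrofuran-2(3H)-one | O=C1C[C@@H](Cc2ccc(OCC=C)c(OC)c2)CO1 | intermediate
13 | vanillin | COc1cc(C=O)ccc1O | starting material
14 | 3-methoxy-4-(prop-2-enyloxy)benzaldehyde | C=CCOc1ccc(C=O)cc1OC | intermediate
15 | lithium enolate of 12, lithium (3R)-3-[3-methoxy-4-(prop-2-enyloxy)benzyl]-2,3-dihydrofuran-5-olate | [Li+].[O-]C1=C[C@@H](Cc2ccc(OCC=C)c(OC)c2)CO1 | intermediate (not isolated)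
16 | (3S,4R)-3-{hydroxy[3-methoxy-4-(prop-2-enyloxy)phenyl]methyl}-4-[3-methoxy-4-(prop-2-enyloxy)benzyl]dihydrofuran-2(3H)-one, both carbinol epimers | O=C1OC[C@H](Cc2ccc(OCC=C)c(OC)c2)[C@H]1C(O)c1ccc(OCC=C)c(OC)c1 | intermediate
17 | (2R,3R)-2-{hydroxy[3-methoxy-4-(prop-2-enyloxy)phenyl]methyl}-3-[3-methoxy-4-(prop-2-enyloxy)benzyl]butane-1,4-diol, both carbinol epimers | OC[C@@H]([C@@H](Cc1ccc(OCC=C)c(OC)c1)CO)C(O)c1ccc(OCC=C)c(OC)c1 | intermediate
18 | p-alkoxybenzylic cation from 17 | OC[C@@H]([C@@H](Cc1ccc(OCC=C)c(OC)c1)CO)[CH+]c1ccc(OCC=C)c(OC)c1 | intermediate (not isolated)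
19 | {(2S,3R,4R)-2-[3-methoxy-4-(prop-2-enyloxy)phenyl]-4-[3-methoxy-4-(prop-2-enyloxy)benzyl]tetrahydrofuran-3-yl}methanol, aryl trans to CH2OH, CH2OH cis to benzyl | OC[C@H]1[C@@H](Cc2ccc(OCC=C)c(OC)c2)CO[C@@H]1c1ccc(OCC=C)c(OC)c1 | intermediate
20 | stearoyl chloride (octadecanoyl chloride) | CCCCCCCCCCCCCCCCCC(=O)Cl | starting material
21 | {(2S,3R,4R)-2-[3-methoxy-4-(prop-2-enyloxy)phenyl]-4-[3-methoxy-4-(prop-2-enyloxy)benzyl]tetrahydrofuran-3-yl}methyl octadecanoate | CCCCCCCCCCCCCCCCCC(=O)OC[C@H]1[C@@H](Cc2ccc(OCC=C)c(OC)c2)CO[C@@H]1c1ccc(OCC=C)c(OC)c1 | intermediate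
22 | [(2S,3R,4R)-2-(4-hydroxy-3-methoxyphenyl)-4-(4-hydroxy-3-methoxybenzyl)tetrahydrofuran-3-yl]methyl octadecanoate | CCCCCCCCCCCCCCCCCC(=O)OC[C@H]1[C@@H](Cc2ccc(O)c(OC)c2)CO[C@@H]1c1ccc(O)c(OC)c1 | target

**Step count and risk**
Total steps: 13. Longest linear sequence: 12 (steps 1–7, then 9–13; step 8 is a one-step branch).

Most likely to fail:

- **Step 11 (acid ring closure).** The benzylic cation can also be trapped by the electron-rich arene of the neighbouring benzyl group (Friedel–Crafts, giving an aryltetralin), or the ring can close 2,3-cis. The fallback sets out from 17 and comes back at 22. Pd(PPh3)4 and morpholine in THF remove both allyl groups from 17 to give (2R,3R)-2-[hydroxy(4-hydroxy-3-methoxyphenyl)methyl]-3-(4-hydroxy-3-methoxybenzyl)butane-1,4-diol F6. As a p-hydroxybenzylic alcohol it closes through its p-quinone methide under far milder acid (pyridinium p-toluenesulfonate, CH2Cl2/THF, rt) to (+)-lariciresinol F7. Immobilised Candida antarctica lipase B (Novozym 435) with vinyl stearate in 2-methylbutan-2-ol at 50 °C then acylates only the primary aliphatic hydroxyl, not the phenols, giving 22.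

- **Step 9 (aldol).** Retro-aldol, incomplete conversion or imperfect anti selectivity are possible. The fallback sets out from 12 and 14 and comes back at 16. The same bond is made by Claisen-type C-acylation: 14 is oxidised (NaClO2, NaH2PO4, 2-methylbut-2-ene, t-BuOH/H2O) to 3-methoxy-4-(prop-2-enyloxy)benzoic acid F1. Oxalyl chloride with catalytic DMF in CH2Cl2 gives 3-methoxy-4-(prop-2-enyloxy)benzoyl chloride F2. The lithium enolate of 12 (LiN(SiMe3)2, 2.1 equiv, THF, −78 °C) is acylated by F2 to (3S,4R)-3-[3-methoxy-4-(prop-2-enyloxy)benzoyl]-4-[3-methoxy-4-(prop-2-enyloxy)benzyl]dihydrofuran-2(3H)-one F3, whose C-3 settles trans through its enol. NaBH4 in MeOH/THF at −20 °C reduces only the ketone and delivers 16 as both carbinol epimers.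

- **Step 10 (LiAlH4 on the free aldol).** The metal aldolate can fragment by retro-aldol before the lactone is reduced. The fallback sets out from 16 and comes back at 17. The carbinol is capped first with TBSOTf and 2,6-lutidine (CH2Cl2, −78 → 0 °C) to give (3S,4R)-3-{[tert-butyl(dimethyl)silyl]oxy[3-methoxy-4-(prop-2-enyloxy)phenyl]methyl}-4-[3-methoxy-4-(prop-2-enyloxy)benzyl]dihydrofuran-2(3H)-one F4. LiAlH4 (THF, 0 °C) then gives (2R,3R)-2-{[tert-butyl(dimethyl)silyl]oxy[3-methoxy-4-(prop-2-enyloxy)phenyl]methyl}-3-[3-methoxy-4-(prop-2-enyloxy)benzyl]butane-1,4-diol F5. Bu4NF in THF removes the silyl group, wherever it may have migrated, to give 17.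

**Further compounds**
F1 | step 9 | 3-methoxy-4-(prop-2-enyloxy)benzoic acid | OC(=O)c1ccc(OCC=C)c(OC)c1
F2 | step 9 | 3-methoxy-4-(prop-2-enyloxy)benzoyl chloride | ClC(=O)c1ccc(OCC=C)c(OC)c1
F3 | step 9 | (3S,4R)-3-[3-methoxy-4-(prop-2-enyloxy)benzoyl]-4-[3-methoxy-4-(prop-2-enyloxy)benzyl]dihydrofuran-2(3H)-one | O=C1OC[C@H](Cc2ccc(OCC=C)c(OC)c2)[C@H]1C(=O)c1ccc(OCC=C)c(OC)c1
F4 | step 10 | (3S,4R)-3-{[tert-butyl(dimethyl)silyl]oxy[3-methoxy-4-(prop-2-enyloxy)phenyl]methyl}-4-[3-methoxy-4-(prop-2-enyloxy)benzyl]dihydrofuran-2(3H)-one, both silyloxy epimers | O=C1OC[C@H](Cc2ccc(OCC=C)c(OC)c2)[C@H]1C(O[Si](C)(C)C(C)(C)C)c1ccc(OCC=C)c(OC)c1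
F5 | step 10 | (2R,3R)-2-{[tert-butyl(dimethyl)silyl]oxy[3-methoxy-4-(prop-2-enyloxy)phenyl]methyl}-3-[3-methoxy-4-(prop-2-enyloxy)benzyl]butane-1,4-diol, both silyloxy epimers | OC[C@@H]([C@@H](Cc1ccc(OCC=C)c(OC)c1)CO)C(O[Si](C)(C)C(C)(C)C)c1ccc(OCC=C)c(OC)c1
F6 | step 11 | (2R,3R)-2-[hydroxy(4-hydroxy-3-methoxyphenyl)methyl]-3-(4-hydroxy-3-methoxybenzyl)butane-1,4-diol, both carbinol epimers | OC[C@@H]([C@@H](Cc1ccc(O)c(OC)c1)CO)C(O)c1ccc(O)c(OC)c1
F7 | step 11 | (+)-lariciresinol, 4-[(2S,3R,4R)-4-(4-hydroxy-3-methoxybenzyl)-3-(hydroxymethyl)tetrahydrofuran-2-yl]-2-methoxyphenol | OC[C@H]1[C@@H](Cc2ccc(O)c(OC)c2)CO[C@@H]1c1ccc(O)c(OC)c1
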